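**Retrosynthetic overview**

- The aryl ether C–O bond is made last by 1,6-conjugate addition of umbelliferone to a 9(11)-methylene-7-en-6-one; this also creates C9–H, so no drimane alcohol or Mitsunobu step is needed.
- The exocyclic methylene comes from the C9 ketone of an ene-dione (Peterson olefination, with the enolisable C6 ketone masked in situ as its enolate).
- The ene-dione decalin comes from one catalytic enantioselective Diels–Alder reaction that desymmetrises C2v-symmetric 2,6-dimethyl-1,4-benzoquinone with 4-methyl-3-silyloxypenta-1,3-diene. This sets the quaternary C10 and delivers the gem-dimethyl group, both ring oxygens and the vinylic methyl.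
- Ring order: ring B is the quinone ring; ring A is formed in the Diels–Alder step; the coumarin is attached last.

Assumptions: compounds 1, 3 and 6 are commercial. The (S)-catalyst in step 2 is assumed to select the quinone face that gives (8aR)-4; if the sense is opposite, the (R)-catalyst is used and nothing else changes. Drimane numbering is used in the explanations (C3 and C6 ketones; C5, C9, C10 stereocentres; C11 = OCH2).

**Step 1**
Reactants: 1, 4-methylpent-1-en-3-one (isopropyl vinyl ketone)
Product: 2, triisopropyl[(4-methylpenta-1,3-dien-3-yl)oxy]silane
Conditions: TIPSOTf (1.1 equiv), Et3N (1.5 equiv), Et2O, 0 °C → rt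
Reagents that add atoms: triisopropylsilyl triflate, CC(C)[Si](OS(=O)(=O)C(F)(F)F)(C(C)C)C(C)C
Why: Soft enolisation to a silyl enol ether (the method used to make 2-silyloxybutadienes from methyl vinyl ketone); the only enolisable hydrogen is the isopropyl methine, so a single regioisomer with no E/Z issue forms.

**Step 2 (key step)**
Reactants: 3, 2,6-dimethyl-1,4-benzoquinone; 2 (1.5 equiv)
Product: 4, (4aS,8aR)-2,5,5,8a-tetramethyl-6-[(triisopropylsilyl)oxy]-4a,5,8,8a-tetrahydronaphthalene-1,4-dione (cis-fused; 4a-H and 8a-CH3 on the same face)
Conditions: (S)-o-tolyl-CBS-oxazaborolidine·Tf2NH (20 mol %), CH2Cl2, −78 → −30 °C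
Reagents that add atoms: none
Why: Proposed new method: a cationic-oxazaborolidine-catalysed quinone Diels–Alder reaction used as a desymmetrisation – the two C=C bonds of 3 are equivalent and their faces enantiotopic, so catalyst face selection (Lewis acid on the unhindered, CH-flanked carbonyl) alone fixes the quaternary C10, with C5–H necessarily cis (corrected in step 3); regiochemistry is enforced sterically, because the CMe2 terminus can only bond to the unsubstituted ring carbon and the CH2 terminus to the methyl-bearing one, which is also the orientation that the gem-dimethyl terminus favours electronically for a quinone complexed at that carbonyl, while the 3-siloxy group raises the HOMO and the s-cis population; the closest known reactions are oxazaborolidinium-catalysed Diels–Alder additions of 2-silyloxybutadienes to methyl-substituted benzoquinones, and what is unproven is a diene with a fully substituted terminus whose siloxy polarisation opposes this orientation.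

**Step 3**
Reactants: 4
Product: 5, (4aR,8aS)-3,4a,8,8-tetramethyl-4-methylidene-4a,5,6,8a-tetrahydronaphthalene-1,7(4H,8H)-dione (trans-fused; 8a-H anti to 4a-CH3)
Conditions: LiHMDS (1.1 equiv), THF, −78 °C; Me3SiCH2Li (2 equiv), −78 → −20 °C; AcOH, −78 °C; then 48% aq HF, MeCN, 0 °C → rt (one pot)
Reagents that add atoms: (trimethylsilyl)methyllithium, [Li]C[Si](C)(C)C (delivers the CH2)
Why: Peterson olefination with in situ enolate protection – C6 is the only enolisable ketone (C9 is flanked by the quaternary C10 and a vinylic carbon), so LiHMDS converts it to its C5 enolate and the organolithium adds only to C9 (cf. organolithium additions to 2,6,6-trimethylcyclohex-2-enone); kinetic reprotonation at C5 anti to the adjacent angular methyl gives the trans ring fusion, and HF then effects β-hydroxysilane elimination and cleaves the silyl enol ether to the C3 ketone.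

**Step 4**
Reactants: 5; 6, umbelliferone (7-hydroxy-2H-chromen-2-one, 2 equiv)
Product: 7, epi-conferdione, 7-{[(1R,4aS,8aS)-2,5,5,8a-tetramethyl-4,6-dioxo-1,4,4a,5,6,7,8,8a-octahydronaphthalen-1-yl]methoxy}-2H-chromen-2-one
Conditions: Cs2CO3 (0.2 equiv), MeCN, 0 °C → rt; AcOH quench as soon as the deconjugated (8-ene) adduct is consumed
Reagents that add atoms: none
Why: Proposed new method: a base-catalysed 1,6-oxa-Michael addition of the phenoxide to the unhindered exocyclic terminus of the 4-methylenecyclohex-2-enone (the 1,4-position is fully substituted), after which the dienolate is protonated reversibly at C7 and productively at C9 from the face anti to the axial C10 methyl, placing CH2OAr cis to that methyl, while phenoxide is too weak a base to enolise C5; the closest known reactions are 1,6-additions of thiols and amines to 6-methylene-Δ4-3-ketosteroids and of phenols to p-quinone methides, and the C9 configuration is kinetic, so the reaction must be stopped before it equilibrates.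

**Compound list**

1 | 4-methylpent-1-en-3-one | C=CC(=O)C(C)C | starting material
2 | triisopropyl[(4-methylpenta-1,3-dien-3-yl)oxy]silane | C=CC(O[Si](C(C)C)(C(C)C)C(C)C)=C(C)C | intermediate
3 | 2,6-dimethyl-1,4-benzoquinone | CC1=CC(=O)C=C(C)C1=O | starting material
4 | (4aS,8aR)-2,5,5,8a-tetramethyl-6-[(triisopropylsilyl)oxy]-4a,5,8,8a-tetrahydronaphthalene-1,4-dione | CC1=CC(=O)[C@H]2C(C)(C)C(O[Si](C(C)C)(C(C)C)C(C)C)=CC[C@@]2(C)C1=O | intermediate
5 | (4aR,8aS)-3,4a,8,8-tetramethyl-4-methylidene-4a,5,6,8a-tetrahydronaphthalene-1,7(4H,8H)-dione | CC1=CC(=O)[C@@H]2C(C)(C)C(=O)CC[C@@]2(C)C1=C | intermediate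
6 | umbelliferone (7-hydroxy-2H-chromen-2-one) | Oc1ccc2ccc(=O)oc2c1 | starting material
7 | epi-conferdione | CC1=CC(=O)[C@@H]2C(C)(C)C(=O)CC[C@@]2(C)[C@@H]1COc1ccc2ccc(=O)oc2c1 | target

**Totals**

Total steps: 4. Longest linear sequence: 4 (1 → 2 → 4 → 5 → 7).

**Steps most likely to fail, with fallbacks**

1. Step 2 (rate, side reactions of the silyl enol ether with the Lewis acid, and enantioselectivity with a hindered diene). Fallback: run the cycloaddition thermally (toluene, 60–80 °C), where the siloxy-bearing terminus is electronically matched to the CH carbon β to the more electrophilic, methyl-flanked carbonyl, to get racemic 4. Then obtain the single enantiomer by resolution (preparative chiral SFC of 5, or CBS kinetic resolution) instead of asymmetric catalysis.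

2. Step 4 (reversibility, phenoxide C-alkylation, drift of C9 to an epimer mixture). Fallback: form the C11–O bond by substitution instead of conjugate addition. Hydroborate the exocyclic alkene while both ketones are still masked as silyl enol ethers (9-BBN then NaBO3; H is delivered irreversibly to C9 anti to the angular methyl), unmask with HF, and couple the primary alcohol with 6 under Mitsunobu conditions.

3. Step 3 (γ- instead of α′-deprotonation would leave C5 cis; addition to the hindered C9 ketone could be slow). Fallback: replace in situ enolate protection by covalent protection. Convert 4 to the isolated 3,6-bis(silyl enol ether) (TIPSOTf/Et3N), methylenate the single remaining ketone with a non-basic titanium reagent (Petasis or Takai–Lombardo), then treat with HF; protodesilylation at C5 anti to the angular methyl sets the trans fusion.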